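## Structural features

The target is a flavanone: a chroman-4-one in which benzo ring A is fused to dihydropyranone ring C, and C2 of ring C carries ring B, a 2-methoxy-1,4-benzoquinone bound through C1' (carbonyls at C2' and C5', methoxy at C4'). Ring A is hexasubstituted with strict alternation of oxygen and carbon: O1 on C8a, methyl on C8, methoxy on C7, methyl on C6, a free hydroxyl on C5 hydrogen-bonded to the C4 ketone, and the acyl carbon C4 on C4a. C2 (S) is the only stereocentre, so there is no neighbouring centre and no relative configuration to control. C2 is, however, a benzylic-type ether carbon β to a ketone: base can open ring C by retro-oxa-Michael elimination to a chalcone, and acid can ionise C2–O1 as long as ring B is an electron-rich arene, and either path erases the configuration. The quinone is the most fragile group (nucleophiles, bases, reductants) and must appear last, whereas the chelated C5 phenol is comparatively inert. The real difficulty is twofold: a fully substituted ring A with every substituent in a defined place, and a single enantiomer at a centre that is easy to lose. The key step exploits the fact that O1 (on C8a) and C4 (on C4a) sit on adjacent carbons of ring A with the C5 oxygen directly beside C4a, which is the pattern a 3-alkoxyaryne acquires when an oxygen nucleophile enters at the remote aryne carbon and the resulting ortho-alkoxy aryl anion is acylated.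

## Logic of the disconnections

**19 ⇒ 18.** No skeletal bond is cut. The C2'=O and C5'=O groups of ring B are traced back to two para-disposed aryl–OCH3 groups. The reason is that a quinone would not survive fluoride, a boron Lewis acid or a carbanion. The gain is a robust arene whose oxygen pattern is that of a cheap acetophenone. The forward step must oxidise ring B only, give the para- and not the ortho-quinone, and leave C2–H and the ring A phenol alone.

**18 ⇒ 17.** The O–H at C5 is traced back to O–CH3. An aryne cannot be generated next to a free hydroxyl, and a methyl ether is the smallest non-acidic, inductively withdrawing group. It also makes the two ether groups of the ring A building block identical, so no oxygen differentiation is needed. The forward step must cleave one methyl ether out of five and must not ionise C2–O1.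

**17 ⇒ 9 + 13 (through 14, 15 and 16).** The bonds O1–C8a and C4a–C4 are cut. They are the only two bonds that tie ring A to the rest of ring C. Cutting both turns the hexasubstituted arene into an aryne equivalent and leaves the stereocentre in an open-chain 3-hydroxy ester. The gain is convergence into two fragments of similar size, with ring formation uncoupled from the setting of configuration. The forward step must add oxygen at the correct aryne carbon, acylate the aryl anion faster than it is protonated, and not expose the alkoxide or the product to base for long.

**13 ⇒ 12 ⇒ 10 + 11.** The carbinol C–H is traced back to a ketone, and the bond between the methylene carbon and the ester carbon is then cut. This reduces the chiral fragment to an aryl methyl ketone and a carbonate. The forward demand is a ketone reduction with high facial selectivity that does not solvolyse the electron-rich benzylic alcohol.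

**9 ⇒ 5 (through 6, 7 and 8).** The C–Si and O–S bonds are cut, leading back to an ortho-bromophenol. Silicon is placed on oxygen first and moved to carbon, so its position is fixed by the position of bromine. The forward demand is a clean halogen–metal exchange and silyl shift on a fully substituted ring.

**5 ⇒ 4 ⇒ 3 ⇒ 2 ⇒ 1.** The C–Br bond is cut. The C8 methyl group is then traced back to a formyl group and the ring–CHO bond is cut, which gives the symmetrical phenol 2. Because 2 has two equivalent ortho positions and a blocked para position, the formylation has no regiochemical choice. The same formyl-to-methyl logic leads from 2 to the purchased aldehyde 1. The forward demand is a deoxygenation that stops at the methyl stage and does not touch aryl ethers.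

## Other disconnections considered

**Alternative 1:** The cut is the C2–C3 bond of ring C.
- Precursor: the racemic enol acetal 5-(benzyloxy)-7-methoxy-6,8-dimethyl-4-methylidene-2-(2,4,5-trimethoxyphenyl)-4H-1,3-benzodioxine A1, assembled from a ring A salicylic acid and the ring B aldehyde by acetalisation and methylenation of the lactone carbonyl.
- Forward step: a chiral BINOL-derived N-triflyl phosphoramide would ionise the acetal C2–O3 bond. Within the chiral ion pair the former methylidene carbon would attack the oxocarbenium carbon, forming C2–C3 and closing ring C. The product would be (2S)-5-(benzyloxy)-7-methoxy-6,8-dimethyl-2-(2,4,5-trimethoxyphenyl)chroman-4-one A2, which hydrogenolysis and the oxidation of step 10 would take to 19.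
- In favour: the stereocentre would be created catalytically in the ring-forming step, from a racemate. The benzyl group would come off under neutral conditions, which is kinder to C2 than the boron Lewis acid of step 9; on this point the alternative is the better plan.
- Against: the oxocarbenium ion is stabilised by the 2,4,5-trimethoxyphenyl group, so it should be long-lived and loosely paired, which weakens facial control. The same acid could re-ionise A2 at C2–O1. The ring A acid needs three differentiated oxygen substituents on a hexasubstituted ring, and the methylenation must work on a hindered, electron-rich lactone.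
- Comparison, structure: the alternative makes one C–C bond and the stereocentre together; the chosen plan makes one C–O and one C–C bond and imports the stereocentre from a ketone hydrogenation.
- Comparison, mechanism: the alternative passes through a cation at C2, the species that threatens the configuration; the chosen plan never breaks a bond at C2.
- Comparison, step economy: the alternative is longer before its key step (oxygen differentiation) and equal after it (two steps). In novelty of the key step the two plans are equal, because the enantioselective form of this rearrangement is as unproven as the aryne annulation.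

**Alternative 2:** The cut removes three bonds of ring B: C1'–C2', C2'–C3' and C5'–C6'.
- Forward step: (2S)-2-ethynyl-5-hydroxy-7-methoxy-6,8-dimethylchroman-4-one A3 would be heated with the alkenyl carbene complex (CO)5Cr=C(OMe)C(OMe)=CH2 A4. The terminal alkyne carbon would bond to the carbene carbon, the substituted alkyne carbon to a CO ligand, and the CO carbon to the vinyl terminus. Ring B would appear as the para-methoxyphenol (2S)-5-hydroxy-2-(2-hydroxy-4,5-dimethoxyphenyl)-7-methoxy-6,8-dimethylchroman-4-one A5. Oxidation as in step 10 would then give 19 with loss of one methanol.
- In favour: the regiochemistry is dictated by the terminal alkyne. A5 is a para-methoxyphenol, which should oxidise to the quinone more easily than a trimethoxyarene. The C5 hydroxyl is already free, and C2 in A3 carries an alkyne and not an electron-rich arene, so no Lewis acid is needed near an ionisable C2. On the endgame the alternative is the better plan. It is also the better on precedent, because this benzannulation is an established reaction class.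
- Against: A3 must itself be made as a single enantiomer and is as base-sensitive as any flavanone. Chromium is used in stoichiometric amount. The free phenol and ketone may divert the vinylketene intermediate to cyclobutenone or furan products on heating. Ring A still has to be built by the same classical chemistry, so nothing is saved there.
- Comparison, structure: the alternative builds ring B (three C–C bonds) and leaves the hard parts, ring A and C2, to other steps; the chosen plan joins ring A to the chain that carries C2.
- Comparison, mechanism: both rely on a high-energy intermediate, a metal carbene in one case and an aryne in the other.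
- Comparison, step economy: about equal, or slightly longer once the chromone, its asymmetric alkynylation and the carbene complex are counted.

**Alternative 3:** The cut removes three bonds of ring A: C5–C6, C7–C8 and C4a–C5.
- Forward step: irradiation of the diazoketone (2S)-6-(2-diazopropanoyl)-2-(2,4,5-trimethoxyphenyl)-2,3-dihydro-4H-pyran-4-one A6 would induce a Wolff rearrangement to a vinylketene. The ketene would add 1-methoxypropyne A7 in a [2+2] sense with the methyl-bearing alkyne carbon bonding to the ketene carbonyl carbon. Heating would open the cyclobutenone and a 6π electrocyclisation onto C4a, followed by tautomerisation, would give (2S)-5-hydroxy-7-methoxy-6,8-dimethyl-2-(2,4,5-trimethoxyphenyl)chroman-4-one A8, which is identical with 18.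
- In favour: all four substituents of ring A would be placed in one operation, with the regiochemistry set by the polarity of the ynol ether. The C5 phenol would be formed free, so step 9 disappears. The reaction class is established. On these three points the alternative is the better plan.
- Against: A6 is a densely functionalised and configurationally fragile 2-aryl-dihydropyranone. It would need an asymmetric hetero-Diels–Alder reaction, acylation at C6 and a diazo transfer. The base of the diazo transfer and the heat of the electrocyclisation can both open the β-aryloxy enone. The photolysis must proceed in the presence of an enone and an electron-rich arene.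
- Comparison, structure: the alternative is the most direct answer to the hexasubstituted ring.
- Comparison, mechanism: it is pericyclic throughout and needs no carbanion, but it places the stereocentre under thermal and basic stress before ring A exists.
- Comparison, step economy: the route to A6 is linear and estimated to be longer than the five steps that lead to 9. After the key step the alternative needs one step against two here, which is a point in its favour.

Key step: step 8

Assumption: (R)-BINAP is taken to give the (3S) carbinol, as is usual for aryl β-keto esters (same facial sense as for alkyl keto esters, with the descriptor inverted because aryl outranks CH2CO2Me); if the sense proved opposite for this substrate the antipodal ligand would be used, and compounds 1, 10 and 11 are regarded as purchasable.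

## Route

Step 1
Reactants: 1 4-hydroxy-2,6-dimethoxybenzaldehyde
Product: 2 3,5-dimethoxy-4-methylphenol
Conditions: H2 (4 atm), Pd/C (10% Pd), AcOH, 40 °C
Reagents that add atoms: none
Why: Catalytic hydrogenation reduces the aldehyde to the benzylic alcohol, and the para-hydroxyl and two ortho-methoxy groups make that alcohol hydrogenolyse readily in acetic acid (benzylic hydrogenolysis), so the formyl group should be taken down to methyl while the aryl ethers stay intact.

Step 2
Reactants: 2 3,5-dimethoxy-4-methylphenol
Product: 3 6-hydroxy-2,4-dimethoxy-3-methylbenzaldehyde
Conditions: MgCl2 (1.5 equiv), Et3N (3.8 equiv), (CH2O)n (6 equiv), MeCN, reflux; 1 M HCl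
Reagents that add atoms: formaldehyde (as paraformaldehyde), C=O
Why: Magnesium-mediated ortho-formylation of a phenol (Casnati–Skattebøl reaction): the ArOMgCl phenoxide delivers formaldehyde to the ortho carbon and a second formaldehyde oxidises the salicyl alkoxide by hydride transfer. The two ortho positions of 2 are equivalent and the para position is blocked, so a single aldehyde is expected, and the formyl group deactivates the ring against a second attack.

Step 3
Reactants: 3 6-hydroxy-2,4-dimethoxy-3-methylbenzaldehyde
Product: 4 3,5-dimethoxy-2,4-dimethylphenol
Conditions: H2 (4 atm), Pd/C (10% Pd), AcOH, 40 °C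
Reagents that add atoms: none
Why: The same hydrogenation and benzylic hydrogenolysis as in step 1, here assisted by the ortho-hydroxyl and the ortho/para-methoxy groups, should convert the second formyl group into the second C-methyl group.

Step 4
Reactants: 4 3,5-dimethoxy-2,4-dimethylphenol
Product: 5 2-bromo-3,5-dimethoxy-4,6-dimethylphenol
Conditions: NBS (1.0 equiv), CH2Cl2, −40 → 0 °C
Reagents that add atoms: N-bromosuccinimide, O=C1CCC(=O)N1Br
Why: Electrophilic aromatic bromination at the only unsubstituted ring carbon, which is activated ortho to the hydroxyl and ortho/para to the two methoxy groups. One equivalent of reagent at low temperature should limit oxidation of the electron-rich phenol.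

Step 5
Reactants: 5 2-bromo-3,5-dimethoxy-4,6-dimethylphenol
Product: 9 3,5-dimethoxy-2,4-dimethyl-6-(trimethylsilyl)phenyl trifluoromethanesulfonate, via aryl trimethylsilyl ether 6 (not isolated), via aryllithium 7 (not isolated), via lithium silylphenoxide 8 (not isolated)
Conditions: HMDS (1.5 equiv), THF, 70 °C, then volatiles removed; n-BuLi (1.1 equiv), THF, −78 °C → rt; Tf2O (1.2 equiv), −78 → 0 °C
Reagents that add atoms: hexamethyldisilazane, C[Si](C)(C)N[Si](C)(C)C; trifluoromethanesulfonic anhydride, O=S(=O)(OS(=O)(=O)C(F)(F)F)C(F)(F)F
Why: O-Silylation, bromine–lithium exchange and a 1,3 oxygen-to-carbon silyl shift (retro-Brook rearrangement), driven by formation of phenoxide 8, should place silicon on the carbon next to oxygen. The phenoxide is then sulfonylated on oxygen, which is the standard entry to ortho-silylaryl triflates.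

Step 6
Reactants: 10 1-(2,4,5-trimethoxyphenyl)ethan-1-one; 11 dimethyl carbonate
Product: 12 methyl 3-oxo-3-(2,4,5-trimethoxyphenyl)propanoate
Conditions: NaH (2.5 equiv), 11 (3 equiv), THF, reflux; AcOH quench
Reagents that add atoms: none
Why: Crossed Claisen condensation: the sodium enolate of 10 attacks the non-enolisable carbonate 11, and deprotonation of the β-keto ester product drives the equilibrium.

Step 7
Reactants: 12 methyl 3-oxo-3-(2,4,5-trimethoxyphenyl)propanoate
Product: 13 methyl (3S)-3-hydroxy-3-(2,4,5-trimethoxyphenyl)propanoate
Conditions: RuCl2[(R)-BINAP](dmf)n (0.5 mol%), H2 (50 atm), MeOH, 50 °C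
Reagents that add atoms: none
Why: Noyori asymmetric hydrogenation of a β-keto ester: the substrate chelates divalent ruthenium through both carbonyl oxygens and hydride goes to the ketone face selected by the (R)-BINAP ligand, which for an aryl keto ester should give the (3S) carbinol. This step sets the only stereocentre of the target.

Step 8
Reactants: 9 3,5-dimethoxy-2,4-dimethyl-6-(trimethylsilyl)phenyl trifluoromethanesulfonate; 13 methyl (3S)-3-hydroxy-3-(2,4,5-trimethoxyphenyl)propanoate
Product: 17 (2S)-5,7-dimethoxy-6,8-dimethyl-2-(2,4,5-trimethoxyphenyl)chroman-4-one, via trimethylsilyl ether 14 (not isolated), via 3,5-dimethoxy-4,6-dimethylbenzyne 15 (not isolated), via tetrabutylammonium alkoxide 16 (not isolated)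
Conditions: 13, Me3SiNEt2 (1.5 equiv), toluene, 50 °C, then volatiles removed; 9 (1.5 equiv), THF, 0 °C; [Bu4N][Ph3SiF2] (1.6 equiv, added over 2 h), 0 °C → rt; AcOH quench
Reagents that add atoms: none
Why: Proposed new method: fluoride from [Bu4N][Ph3SiF2] removes the aryl trimethylsilyl group of 9 with loss of triflate to give aryne 15 and in the same medium cleaves the O–Si bond of 14 to give the proton-free alkoxide 16, which adds through oxygen to the aryne carbon that becomes C8a; the carbanion left on C4a then attacks the ester carbonyl, forms C4a–C4 and expels methoxide, which is taken up by silicon of unreacted 9 or 14 and so carries the process on without a strong base building up. The closest known reaction types are the fluoride-induced annulation of arynes with salicylate esters to xanthones, the insertion of arynes into carboxylic acids to give ortho-hydroxyaryl ketones, and Parham-type cycloacylation of ortho-metalated aryl ethers onto a tethered ester; new here is an aliphatic, enolisable 3-oxy ester as the four-atom partner. Ring C closes in the 6-exo-trig mode, the aryl carbanion attacking a carbonyl group that lies outside the ring being formed. No stereocentre is created: C2 stems from 13, none of its four bonds is touched, and the (S) descriptor is unchanged because the priority order O > aryl > CH2 is the same before and after. The step needs regioselective addition to the aryne, which the C5 methoxy group should secure by polarising and distorting the triple bond so that the nucleophile enters at the remote carbon and the charge develops ortho to oxygen, with the C8 methyl offering only mild steric opposition. It also needs acylation to outrun protonation of the aryl anion, which the absence of O–H and N–H donors (silyl ether in place of the free alcohol, THF in place of acetonitrile) and the six-membered intramolecular transition state should secure. Slow addition of fluoride at 0 °C and an acetic acid quench keep short the exposure of 16 to retro-aldol cleavage and of 17 to base-induced ring opening.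

Step 9
Reactants: 17 (2S)-5,7-dimethoxy-6,8-dimethyl-2-(2,4,5-trimethoxyphenyl)chroman-4-one
Product: 18 (2S)-5-hydroxy-7-methoxy-6,8-dimethyl-2-(2,4,5-trimethoxyphenyl)chroman-4-one
Conditions: BCl3 (1.2 equiv), CH2Cl2, −78 → −40 °C; cold water quench
Reagents that add atoms: none
Why: Chelation-controlled ether cleavage: boron bridges the C4 carbonyl oxygen and the peri C5 methoxy oxygen in a six-membered chelate and chloride removes that methyl group, whereas the other four methoxy groups have no neighbouring carbonyl. Low temperature and a small excess of reagent are chosen so that C2–O1 is not ionised.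

Step 10
Reactants: 18 (2S)-5-hydroxy-7-methoxy-6,8-dimethyl-2-(2,4,5-trimethoxyphenyl)chroman-4-one
Product: 19 2-[(2S)-5-hydroxy-7-methoxy-6,8-dimethyl-4-oxochroman-2-yl]-5-methoxycyclohexa-2,5-diene-1,4-dione
Conditions: (NH4)2Ce(NO3)6 (2.2 equiv), MeCN–H2O (2:1), 0 °C, 10 min
Reagents that add atoms: water, O
Why: Oxidative demethylation of a para-dimethoxyarene: tetravalent cerium removes electrons from the most electron-rich ring (ring B), water adds at C2' and C5' and two molecules of methanol leave, which should give the para-quinone and keep the C4' methoxy group. Ring A is an acyl-deactivated, hydrogen-bonded phenol without a para oxygen pair and should be spared in a short reaction at 0 °C.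

## Compound list

1 | 4-hydroxy-2,6-dimethoxybenzaldehyde | O=Cc1c(OC)cc(O)cc1OC | starting material
2 | 3,5-dimethoxy-4-methylphenol | Cc1c(OC)cc(O)cc1OC | intermediate
3 | 6-hydroxy-2,4-dimethoxy-3-methylbenzaldehyde | O=Cc1c(OC)c(C)c(OC)cc1O | intermediate
4 | 3,5-dimethoxy-2,4-dimethylphenol | Cc1c(O)cc(OC)c(C)c1OC | intermediate
5 | 2-bromo-3,5-dimethoxy-4,6-dimethylphenol | Cc1c(O)c(Br)c(OC)c(C)c1OC | intermediate
6 | (2-bromo-3,5-dimethoxy-4,6-dimethylphenoxy)trimethylsilane | Cc1c(O[Si](C)(C)C)c(Br)c(OC)c(C)c1OC | intermediate
7 | [2,4-dimethoxy-3,5-dimethyl-6-(trimethylsilyloxy)phenyl]lithium | [Li]c1c(O[Si](C)(C)C)c(C)c(OC)c(C)c1OC | intermediate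
8 | lithium 3,5-dimethoxy-2,4-dimethyl-6-(trimethylsilyl)phenolate | [Li+].[O-]c1c(C)c(OC)c(C)c(OC)c1[Si](C)(C)C | intermediate
9 | 3,5-dimethoxy-2,4-dimethyl-6-(trimethylsilyl)phenyl trifluoromethanesulfonate | COc1c(C)c(OC)c([Si](C)(C)C)c(OS(=O)(=O)C(F)(F)F)c1C | intermediate
10 | 1-(2,4,5-trimethoxyphenyl)ethan-1-one | CC(=O)c1cc(OC)c(OC)cc1OC | starting material
11 | dimethyl carbonate | COC(=O)OC | starting material
12 | methyl 3-oxo-3-(2,4,5-trimethoxyphenyl)propanoate | COC(=O)CC(=O)c1cc(OC)c(OC)cc1OC | intermediate
13 | methyl (3S)-3-hydroxy-3-(2,4,5-trimethoxyphenyl)propanoate | COC(=O)C[C@H](O)c1cc(OC)c(OC)cc1OC | intermediate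
14 | methyl (3S)-3-(2,4,5-trimethoxyphenyl)-3-[(trimethylsilyl)oxy]propanoate | COC(=O)C[C@H](O[Si](C)(C)C)c1cc(OC)c(OC)cc1OC | intermediate
15 | 3,5-dimethoxy-4,6-dimethylbenzyne (1,2-didehydro-3,5-dimethoxy-4,6-dimethylbenzene) | CC1=C(OC)C(C)=C(OC)C#C1 | intermediate
16 | tetrabutylammonium (1S)-3-methoxy-3-oxo-1-(2,4,5-trimethoxyphenyl)propan-1-olate | COC(=O)C[C@H]([O-])c1cc(OC)c(OC)cc1OC.CCCC[N+](CCCC)(CCCC)CCCC | intermediate
17 | (2S)-5,7-dimethoxy-6,8-dimethyl-2-(2,4,5-trimethoxyphenyl)chroman-4-one | COc1cc(OC)c([C@@H]2CC(=O)c3c(OC)c(C)c(OC)c(C)c3O2)cc1OC | intermediate
18 | (2S)-5-hydroxy-7-methoxy-6,8-dimethyl-2-(2,4,5-trimethoxyphenyl)chroman-4-one | COc1cc(OC)c([C@@H]2CC(=O)c3c(O)c(C)c(OC)c(C)c3O2)cc1OC | intermediate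
19 | 2-[(2S)-5-hydroxy-7-methoxy-6,8-dimethyl-4-oxochroman-2-yl]-5-methoxycyclohexa-2,5-diene-1,4-dione | COC1=CC(=O)C([C@@H]2CC(=O)c3c(O)c(C)c(OC)c(C)c3O2)=CC1=O | target

## Step count and least certain steps

Total step count: 10. Longest linear sequence: 8 (steps 1 to 5, then 8, 9 and 10); the second branch (steps 6 and 7) joins at step 8.

**Step 8 (key step, proposed new method).**
- Most likely failure: protonation of the C4a aryl anion before it reaches the ester, by proton transfer from the α-methylene of the ester through a six-membered transition state or from adventitious donors. This would stop the sequence at the open aryl ether, or after α-deprotonation lead to β-elimination of the aryloxide.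
- Further risks: retro-aldol cleavage of alkoxide 16, which would erode the configuration; transfer of the triflyl group from 9 to the alkoxide; addition to the aryne in the opposite orientation; and base-induced opening of ring C in 17.
- Fallback (known chemistry), from 4 back to 17: Friedel–Crafts acetylation of 4 at its one free ring position (Ac2O, BF3·OEt2) would give 1-(2-hydroxy-4,6-dimethoxy-3,5-dimethylphenyl)ethan-1-one F1. Condensation with N,N-dimethylformamide dimethyl acetal would give the enaminone (2E)-3-(dimethylamino)-1-(2-hydroxy-4,6-dimethoxy-3,5-dimethylphenyl)prop-2-en-1-one F2, which should close under acid to 5,7-dimethoxy-6,8-dimethyl-4H-chromen-4-one F3. Asymmetric conjugate addition of purchased (2,4,5-trimethoxyphenyl)boronic acid to F3, catalysed by Pd(OCOCF3)2 with a chiral tert-butyl pyridine–oxazoline ligand (NH4PF6, H2O, ClCH2CH2Cl, 60 °C, the ligand antipode chosen to give the 2S product), would then deliver 17. Steps 4 to 7 would be dropped. The weak point of this fallback is the ortho-substituted, protodeboronation-prone boronic acid.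

**Step 9.**
- Most likely failure: heterolysis of the C2–O1 bond under the boron Lewis acid, because the 2,4,5-trimethoxyphenyl group stabilises positive charge at C2. Reclosure would then give a lower enantiomeric purity. Cleavage of a second methyl ether, most likely the twisted one at C7, is the other risk.
- Fallback, from 17 to 19 with the last two operations in reverse order: oxidation of 17 with (NH4)2Ce(NO3)6 as in step 10 would give 2-[(2S)-5,7-dimethoxy-6,8-dimethyl-4-oxochroman-2-yl]-5-methoxycyclohexa-2,5-diene-1,4-dione F4. Its ring B is electron-poor and can no longer support ionisation at C2. BCl3 at −78 °C would then cleave the chelated C5 ether to give 19 directly. The price is exposure of the quinone to a Lewis acid and chloride, which is why this order is not the first choice.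

**Step 7.**
- Most likely failure: slow reduction and lower facial selectivity, because the ketone is deactivated by the ortho- and para-methoxy groups. Solvolysis of the electron-rich benzylic alcohol (racemisation or O-methylation) by traces of HCl released from the catalyst in methanol is the second risk.
- Fallback, from 12 to 13: asymmetric transfer hydrogenation with RuCl[(S,S)-TsDPEN](p-cymene) in HCO2H/Et3N at 30 °C. It works through an outer-sphere bifunctional mechanism in which the face is selected by the aryl group and not by chelation, and it avoids chloride-derived acid in methanol. This fallback makes no new compound (F0).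

**Step 5.**
- Most likely failure: quenching of aryllithium 7 by proton sources, or its butylation by the 1-bromobutane formed in the exchange, before the silyl group has migrated. Incomplete sulfonylation of the hindered phenoxide 8 is the other risk.
- Fallback, from 4 to 9 without bromine (replaces steps 4 and 5): carbamoylation of 4 with isopropyl isocyanate (Et3N, CH2Cl2) would give 3,5-dimethoxy-2,4-dimethylphenyl N-(propan-2-yl)carbamate F5. In situ N-silylation, carbamate-directed ortho-lithiation (n-BuLi, TMEDA, −78 °C) and a Me3SiCl quench would give 3,5-dimethoxy-2,4-dimethyl-6-(trimethylsilyl)phenyl N-(propan-2-yl)carbamate F6. Cleavage of the carbamate with Et2NH and DBU followed in the same flask by PhNTf2 would give 9. The point to watch is lateral lithiation of the C2 methyl group in competition with ring lithiation.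

## Further compounds

F1 | step 8 | 1-(2-hydroxy-4,6-dimethoxy-3,5-dimethylphenyl)ethan-1-one | CC(=O)c1c(O)c(C)c(OC)c(C)c1OC
F2 | step 8 | (2E)-3-(dimethylamino)-1-(2-hydroxy-4,6-dimethoxy-3,5-dimethylphenyl)prop-2-en-1-one | CN(C)/C=C/C(=O)c1c(O)c(C)c(OC)c(C)c1OC
F3 | step 8 | 5,7-dimethoxy-6,8-dimethyl-4H-chromen-4-one | O=c1ccoc2c(C)c(OC)c(C)c(OC)c12
F4 | step 9 | 2-[(2S)-5,7-dimethoxy-6,8-dimethyl-4-oxochroman-2-yl]-5-methoxycyclohexa-2,5-diene-1,4-dione | COC1=CC(=O)C([C@@H]2CC(=O)c3c(OC)c(C)c(OC)c(C)c3O2)=CC1=O
F0 | step 7 | none | none
F5 | step 5 | 3,5-dimethoxy-2,4-dimethylphenyl N-(propan-2-yl)carbamate | CC(C)NC(=O)Oc1cc(OC)c(C)c(OC)c1C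
F6 | step 5 | 3,5-dimethoxy-2,4-dimethyl-6-(trimethylsilyl)phenyl N-(propan-2-yl)carbamate | CC(C)NC(=O)Oc1c(C)c(OC)c(C)c(OC)c1[Si](C)(C)C
A1 | alternative 1 | 5-(benzyloxy)-7-methoxy-6,8-dimethyl-4-methylidene-2-(2,4,5-trimethoxyphenyl)-4H-1,3-benzodioxine (racemic) | C=C1OC(c2cc(OC)c(OC)cc2OC)Oc2c(C)c(OC)c(C)c(OCc3ccccc3)c21
A2 | alternative 1 | (2S)-5-(benzyloxy)-7-methoxy-6,8-dimethyl-2-(2,4,5-trimethoxyphenyl)chroman-4-one | COc1cc(OC)c([C@@H]2CC(=O)c3c(OCc4ccccc4)c(C)c(OC)c(C)c3O2)cc1OC
A3 | alternative 2 | (2S)-2-ethynyl-5-hydroxy-7-methoxy-6,8-dimethylchroman-4-one | C#C[C@@H]1CC(=O)c2c(O)c(C)c(OC)c(C)c2O1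
A4 | alternative 2 | pentacarbonyl[methoxy(1-methoxyethenyl)methylidene]chromium, (CO)5Cr=C(OMe)C(OMe)=CH2 | COC(=C)C(OC)=[Cr](=C=O)(=C=O)(=C=O)(=C=O)=C=O
A5 | alternative 2 | (2S)-5-hydroxy-2-(2-hydroxy-4,5-dimethoxyphenyl)-7-methoxy-6,8-dimethylchroman-4-one | COc1cc(O)c([C@@H]2CC(=O)c3c(O)c(C)c(OC)c(C)c3O2)cc1OC
A6 | alternative 3 | (2S)-6-(2-diazopropanoyl)-2-(2,4,5-trimethoxyphenyl)-2,3-dihydro-4H-pyran-4-one | CC(=[N+]=[N-])C(=O)C1=CC(=O)C[C@@H](c2cc(OC)c(OC)cc2OC)O1
A7 | alternative 3 | 1-methoxypropyne | CC#COC
A8 | alternative 3 | (2S)-5-hydroxy-7-methoxy-6,8-dimethyl-2-(2,4,5-trimethoxyphenyl)chroman-4-one | COc1cc(OC)c([C@@H]2CC(=O)c3c(O)c(C)c(OC)c(C)c3O2)cc1OC
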